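**Plan**
1. Retrosynthesis: the five O-benzyl groups come off last. In ring C (the pyranone: O1, C2, C3, C4, C4a, C8a) the C2–C3 bond is cut and the 3-OH oxygen is reconnected to C2. This turns the flavanonol into a seven-membered 2-aryl-1,3-benzodioxepin-5-one (a cyclic acetal), which is cut into a dihydrobenzofuran-4-carbaldehyde and a ring A ω-hydroxyacetophenone. The dihydrofuran ring is cut at its C3–C2 bond.
2. Enabling feature: C2 of ring C is benzylic and already bound to O1, and C3 carries OH next to the C4 ketone. C2–C3 therefore joins an acetal-level carbon to an enolisable, oxygen-bearing carbon, so the 3-OH oxygen can bridge C2 and C3 in a temporary seven-membered ring and leave it by a 1,2-shift (O to C) from the C3 enolate.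
3. Forward order: benzofuran arene from a bromophenol (Claisen rearrangement, etherification, oxidative cleavage, diazo transfer); dihydrofuran ring by rhodium-carbenoid C–H insertion; formylation at C4; seven-membered acetal ring with the ring A ketol; ring contraction to the pyranone; hydrogenolysis.
4. Stereochemistry: benzofuran C2 from the chiral catalyst Rh2(S-PTTL)4, C3 by base epimerisation to trans; flavanonol C2 from the acetal carbon (retention in the shift; the two acetal epimers interconvert under the acid of step 12 and the unwanted one is fed back into it), C3 trans to C2.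

Key step: step 13

Assumption: dirhodium tetrakis[N-phthaloyl-(S)-tert-leucinate] is taken to induce the (2R) configuration in step 6 (its enantiomer is used should the sense be opposite), and no facial preference is assumed at the acetal carbon in step 12, which relies only on the acid-catalysed interconversion of the two acetal epimers.

Step 1
Reactants: 1 2-(benzyloxy)-5-bromophenol
Product: 2 2-(allyloxy)-1-(benzyloxy)-4-bromobenzene
Conditions: allyl bromide, K2CO3, DMF, rt
Reagents that add atoms: allyl bromide, C=CCBr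
Why: Williamson ether synthesis on the only free phenol should give the allyl aryl ether needed for the sigmatropic step.

Step 2
Reactants: 2 2-(allyloxy)-1-(benzyloxy)-4-bromobenzene
Product: 3 2-allyl-6-(benzyloxy)-3-bromophenol
Conditions: PhNEt2, 190 °C
Reagents that add atoms: none
Why: Aromatic Claisen rearrangement should deliver the allyl group to the single free ortho carbon (next to bromine), because the other ortho carbon carries the benzyloxy group.

Step 3
Reactants: 3 2-allyl-6-(benzyloxy)-3-bromophenol; 4 [4-(benzyloxy)-3-methoxyphenyl]methanol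
Product: 5 1-(benzyloxy)-2-{[4-(benzyloxy)-3-methoxyphenyl]methoxy}-4-bromo-3-allylbenzene
Conditions: PPh3, DIAD, THF, 0 °C → rt
Reagents that add atoms: none
Why: Mitsunobu etherification of the phenol with the primary benzylic alcohol should install the O–CH2–aryl group whose benzylic hydrogens are later used for C–H insertion.

Step 4
Reactants: 5 1-(benzyloxy)-2-{[4-(benzyloxy)-3-methoxyphenyl]methoxy}-4-bromo-3-allylbenzene
Product: 6 methyl 2-[3-(benzyloxy)-2-{[4-(benzyloxy)-3-methoxyphenyl]methoxy}-6-bromophenyl]acetate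
Conditions: O3, NaOH (2.5 M in MeOH), CH2Cl2, −78 °C
Reagents that add atoms: ozone, [O-][O+]=O; methanol, CO
Why: Ozonolysis of the terminal alkene in methanolic NaOH (oxidative cleavage with in situ oxidation to the methyl ester) should shorten the allyl group by one carbon to the arylacetate, the alkene being far more reactive towards ozone than the alkoxyarenes.

Step 5
Reactants: 6 methyl 2-[3-(benzyloxy)-2-{[4-(benzyloxy)-3-methoxyphenyl]methoxy}-6-bromophenyl]acetate
Product: 7 methyl 2-[3-(benzyloxy)-2-{[4-(benzyloxy)-3-methoxyphenyl]methoxy}-6-bromophenyl]-2-diazoacetate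
Conditions: 4-acetamidobenzenesulfonyl azide, DBU, MeCN, 0 °C → rt
Reagents that add atoms: 4-acetamidobenzenesulfonyl azide, CC(=O)Nc1ccc(cc1)S(=O)(=O)N=[N+]=[N-]
Why: Regitz diazo transfer to the enolate of the arylacetate should give the donor/acceptor diazo ester.

Step 6
Reactants: 7 methyl 2-[3-(benzyloxy)-2-{[4-(benzyloxy)-3-methoxyphenyl]methoxy}-6-bromophenyl]-2-diazoacetate
Product: 8 methyl (2R,3S)-7-(benzyloxy)-2-[4-(benzyloxy)-3-methoxyphenyl]-4-bromo-2,3-dihydro-1-benzofuran-3-carboxylate (2,3-cis)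
Conditions: dirhodium tetrakis[N-phthaloyl-(S)-tert-leucinate], Rh2(S-PTTL)4 (1 mol %), toluene, −60 °C
Reagents that add atoms: none
Why: Intramolecular 1,5 C–H insertion of the donor/acceptor rhodium carbenoid into the O–CH2–aryl group should close the dihydrofuran ring cis-selectively, the chiral carboxylate ligands choosing one of the two enantiotopic benzylic hydrogens and so setting C2 as R.

Step 7
Reactants: 8 methyl (2R,3S)-7-(benzyloxy)-2-[4-(benzyloxy)-3-methoxyphenyl]-4-bromo-2,3-dihydro-1-benzofuran-3-carboxylate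
Product: 9 methyl (2R,3R)-7-(benzyloxy)-2-[4-(benzyloxy)-3-methoxyphenyl]-4-bromo-2,3-dihydro-1-benzofuran-3-carboxylate (2,3-trans)
Conditions: NaOMe (0.3 equiv), MeOH/THF, rt
Reagents that add atoms: none
Why: Base-mediated epimerisation through the ester enolate should convert C3 to the thermodynamically favoured trans arrangement while C2 is untouched.

Step 8
Reactants: 9 methyl (2R,3R)-7-(benzyloxy)-2-[4-(benzyloxy)-3-methoxyphenyl]-4-bromo-2,3-dihydro-1-benzofuran-3-carboxylate
Product: 10 [(2R,3S)-7-(benzyloxy)-2-[4-(benzyloxy)-3-methoxyphenyl]-4-bromo-2,3-dihydro-1-benzofuran-3-yl]methanol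
Conditions: LiAlH4, THF, 0 °C
Reagents that add atoms: none
Why: Hydride reduction of the ester should give the hydroxymethyl group, the aryl bromide and benzyl ethers being inert at 0 °C.

Step 9
Reactants: 10 [(2R,3S)-7-(benzyloxy)-2-[4-(benzyloxy)-3-methoxyphenyl]-4-bromo-2,3-dihydro-1-benzofuran-3-yl]methanol
Product: 11 (2R,3S)-7-(benzyloxy)-2-[4-(benzyloxy)-3-methoxyphenyl]-3-[(benzyloxy)methyl]-4-bromo-2,3-dihydro-1-benzofuran
Conditions: NaH, BnBr, n-Bu4NI (5 mol %), DMF, 0 °C → rt
Reagents that add atoms: benzyl bromide, BrCc1ccccc1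
Why: Williamson benzylation should protect the primary alcohol with the same group as the phenols so that one final hydrogenolysis frees all hydroxyls.

Step 10
Reactants: 11 (2R,3S)-7-(benzyloxy)-2-[4-(benzyloxy)-3-methoxyphenyl]-3-[(benzyloxy)methyl]-4-bromo-2,3-dihydro-1-benzofuran
Product: 13 (2R,3S)-7-(benzyloxy)-2-[4-(benzyloxy)-3-methoxyphenyl]-3-[(benzyloxy)methyl]-2,3-dihydro-1-benzofuran-4-carbaldehyde, via aryllithium 12 (not isolated)
Conditions: n-BuLi, THF, −78 °C; DMF, −78 → 0 °C; H2O
Reagents that add atoms: N,N-dimethylformamide, CN(C)C=O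
Why: Bromine–lithium exchange followed by formylation with DMF (Bouveault-type aldehyde synthesis) should place the aldehyde at C4, the exchange being faster than deprotonation of the benzylic ethers at −78 °C.

Step 11
Reactants: 14 1-[2,4-bis(benzyloxy)-6-hydroxyphenyl]ethan-1-one
Product: 16 1-[2,4-bis(benzyloxy)-6-hydroxyphenyl]-2-hydroxyethan-1-one, via bis-silyl enol ether 15 (not isolated)
Conditions: Me3SiOTf, Et3N, CH2Cl2, 0 °C; mCPBA, NaHCO3, CH2Cl2, −20 °C; aq citric acid, THF, rt
Reagents that add atoms: 3-chloroperoxybenzoic acid, OOC(=O)c1cccc(Cl)c1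
Why: Rubottom oxidation (epoxidation of the silyl enol ether, silyl migration and desilylation) should hydroxylate the methyl ketone while the phenol is masked as its silyl ether, which avoids the cyclisation to a coumaranone that an alpha-halo ketone would undergo.

Step 12
Reactants: 13 (2R,3S)-7-(benzyloxy)-2-[4-(benzyloxy)-3-methoxyphenyl]-3-[(benzyloxy)methyl]-2,3-dihydro-1-benzofuran-4-carbaldehyde; 16 1-[2,4-bis(benzyloxy)-6-hydroxyphenyl]-2-hydroxyethan-1-one
Product: 19 (2R)-6,8-bis(benzyloxy)-2-[(2R,3S)-7-(benzyloxy)-2-[4-(benzyloxy)-3-methoxyphenyl]-3-[(benzyloxy)methyl]-2,3-dihydro-1-benzofuran-4-yl]-4H-1,3-benzodioxepin-5-one, via dimethyl acetal 17 (not isolated), via acetal epimer 18 (not isolated)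
Conditions: HC(OMe)3, camphorsulfonic acid (5 mol %), MeOH, rt, concentrate; then 16, camphorsulfonic acid (5 mol %), toluene, 5 Å molecular sieves, 50 °C, held until the epimer ratio is constant; chromatography, the epimer-containing remainder returned unpurified to camphorsulfonic acid, toluene, 50 °C
Reagents that add atoms: none
Why: Acid-catalysed transacetalisation driven by removal of methanol should close the seven-membered mixed acetal on the primary hydroxyl and the phenol of 16; because the acetal carbon is para to the 7-benzyloxy group, the ring reopens reversibly to a stabilised oxocarbenium ion under the same acid, so the (2S)-epimer 18 that forms alongside is converted into 19 in the flask, and the part of it that remains after chromatography is fed back into the equilibration so that the material is funnelled to 19.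

Step 13
Reactants: 19 (2R)-6,8-bis(benzyloxy)-2-[(2R,3S)-7-(benzyloxy)-2-[4-(benzyloxy)-3-methoxyphenyl]-3-[(benzyloxy)methyl]-2,3-dihydro-1-benzofuran-4-yl]-4H-1,3-benzodioxepin-5-one
Product: 21 (2R,3R)-5,7-bis(benzyloxy)-2-[(2R,3S)-7-(benzyloxy)-2-[4-(benzyloxy)-3-methoxyphenyl]-3-[(benzyloxy)methyl]-2,3-dihydro-1-benzofuran-4-yl]-3-hydroxy-2,3-dihydro-4H-chromen-4-one, via lithium enolate 20 (not isolated)
Conditions: LiN(SiMe3)2 (1.2 equiv), THF, −78 → 0 °C; AcOH, −78 °C
Reagents that add atoms: none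
Why: Proposed new method: LiN(SiMe3)2 removes a proton from the only enolisable position, the OCH2 carbon between the ring ketone and the acetal oxygen, to give enolate 20; the bond from this oxygen to the acetal carbon then breaks (homolysis to a benzylic, aryloxy-substituted radical and a semidione radical anion, held together by the ring A tether) and the acetal carbon rebonds to the former enolate carbon, that is a [1,2]-Wittig shift from O to C that expels the oxygen from the ring as the 3-alkoxide and leaves the six-membered pyranone. The closest known reaction types are the [1,2]-Wittig rearrangement of enolates of alpha-alkoxy ketones and esters, its variant with acetal carbons as migrating groups, and ring-contracting [1,2]-Wittig shifts of cyclic benzylic ethers; an ionic course (the enolate carbon displaces the ring A phenoxide at the acetal carbon to a trans-epoxy ketone, which the phenoxide reopens at the benzylic carbon) would lead to a diastereomeric alkoxide. The pyranone ring closes by C2–C3 bond formation inside the seven-membered ring, a transannular 1,2-shift that amounts to a 6-endo closure onto the former acetal carbon (in the ionic course a 6-endo opening of the epoxide). C2 is controlled by the acetal stereocentre of 19, because the new C–C bond forms on the face from which the oxygen departs (retention in the tethered radical pair), so the (2R)-acetal should give (2R). C3 is controlled by C2, since collapse through the half-chair with the aryl and oxido groups both pseudo-equatorial gives the 2,3-trans (3R) isomer, which is also the thermodynamically preferred flavanonol. The step needs bond formation at the former OCH2 carbon and not at the ketone carbon of the semidione (which would give a five-membered 3-formyl-3-hydroxy-dihydrobenzofuran); the lower steric demand of that carbon and the retention of the aryl ketone conjugated with electron-rich ring A should secure this, and the low-temperature AcOH quench keeps the base-sensitive flavanonol from ring opening.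

Step 14
Reactants: 21 (2R,3R)-5,7-bis(benzyloxy)-2-[(2R,3S)-7-(benzyloxy)-2-[4-(benzyloxy)-3-methoxyphenyl]-3-[(benzyloxy)methyl]-2,3-dihydro-1-benzofuran-4-yl]-3-hydroxy-2,3-dihydro-4H-chromen-4-one
Product: 22 (2R,3R)-3,5,7-trihydroxy-2-[(2R,3S)-7-hydroxy-2-(4-hydroxy-3-methoxyphenyl)-3-(hydroxymethyl)-2,3-dihydro-1-benzofuran-4-yl]-2,3-dihydro-4H-chromen-4-one
Conditions: H2 (1 atm), Pd/C (10 wt %), EtOAc/MeOH, rt
Reagents that add atoms: none
Why: Catalytic hydrogenolysis should remove the five O-benzyl groups faster than it cleaves the two cyclic benzylic C–O bonds or reduces the aryl ketone, and it touches no stereocentre.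

**Compound list**
1 | 2-(benzyloxy)-5-bromophenol | Oc1cc(Br)ccc1OCc1ccccc1 | starting material
2 | 2-(allyloxy)-1-(benzyloxy)-4-bromobenzene | C=CCOc1cc(Br)ccc1OCc1ccccc1 | intermediate
3 | 2-allyl-6-(benzyloxy)-3-bromophenol | C=CCc1c(Br)ccc(OCc2ccccc2)c1O | intermediate
4 | [4-(benzyloxy)-3-methoxyphenyl]methanol | OCc1ccc(OCc2ccccc2)c(OC)c1 | starting material
5 | 1-(benzyloxy)-2-{[4-(benzyloxy)-3-methoxyphenyl]methoxy}-4-bromo-3-allylbenzene | C=CCc1c(Br)ccc(OCc2ccccc2)c1OCc1ccc(OCc2ccccc2)c(OC)c1 | intermediate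
6 | methyl 2-[3-(benzyloxy)-2-{[4-(benzyloxy)-3-methoxyphenyl]methoxy}-6-bromophenyl]acetate | COC(=O)Cc1c(Br)ccc(OCc2ccccc2)c1OCc1ccc(OCc2ccccc2)c(OC)c1 | intermediate
7 | methyl 2-[3-(benzyloxy)-2-{[4-(benzyloxy)-3-methoxyphenyl]methoxy}-6-bromophenyl]-2-diazoacetate | COC(=O)C(=[N+]=[N-])c1c(Br)ccc(OCc2ccccc2)c1OCc1ccc(OCc2ccccc2)c(OC)c1 | intermediate
8 | methyl (2R,3S)-7-(benzyloxy)-2-[4-(benzyloxy)-3-methoxyphenyl]-4-bromo-2,3-dihydro-1-benzofuran-3-carboxylate (cis) | COc1cc([C@@H]2Oc3c(OCc4ccccc4)ccc(Br)c3[C@@H]2C(=O)OC)ccc1OCc1ccccc1 | intermediate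
9 | methyl (2R,3R)-7-(benzyloxy)-2-[4-(benzyloxy)-3-methoxyphenyl]-4-bromo-2,3-dihydro-1-benzofuran-3-carboxylate (trans) | COc1cc([C@@H]2Oc3c(OCc4ccccc4)ccc(Br)c3[C@H]2C(=O)OC)ccc1OCc1ccccc1 | intermediate
10 | [(2R,3S)-7-(benzyloxy)-2-[4-(benzyloxy)-3-methoxyphenyl]-4-bromo-2,3-dihydro-1-benzofuran-3-yl]methanol | COc1cc([C@@H]2Oc3c(OCc4ccccc4)ccc(Br)c3[C@H]2CO)ccc1OCc1ccccc1 | intermediate
11 | (2R,3S)-7-(benzyloxy)-2-[4-(benzyloxy)-3-methoxyphenyl]-3-[(benzyloxy)methyl]-4-bromo-2,3-dihydro-1-benzofuran | COc1cc([C@@H]2Oc3c(OCc4ccccc4)ccc(Br)c3[C@H]2COCc2ccccc2)ccc1OCc1ccccc1 | intermediate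
12 | [(2R,3S)-7-(benzyloxy)-2-[4-(benzyloxy)-3-methoxyphenyl]-3-[(benzyloxy)methyl]-2,3-dihydro-1-benzofuran-4-yl]lithium | COc1cc([C@@H]2Oc3c(OCc4ccccc4)ccc([Li])c3[C@H]2COCc2ccccc2)ccc1OCc1ccccc1 | intermediate
13 | (2R,3S)-7-(benzyloxy)-2-[4-(benzyloxy)-3-methoxyphenyl]-3-[(benzyloxy)methyl]-2,3-dihydro-1-benzofuran-4-carbaldehyde | COc1cc([C@@H]2Oc3c(OCc4ccccc4)ccc(C=O)c3[C@H]2COCc2ccccc2)ccc1OCc1ccccc1 | intermediate
14 | 1-[2,4-bis(benzyloxy)-6-hydroxyphenyl]ethan-1-one | CC(=O)c1c(O)cc(OCc2ccccc2)cc1OCc1ccccc1 | starting material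
15 | {[1-{2,4-bis(benzyloxy)-6-[(trimethylsilyl)oxy]phenyl}ethenyl]oxy}trimethylsilane | C=C(O[Si](C)(C)C)c1c(O[Si](C)(C)C)cc(OCc2ccccc2)cc1OCc1ccccc1 | intermediate
16 | 1-[2,4-bis(benzyloxy)-6-hydroxyphenyl]-2-hydroxyethan-1-one | OCC(=O)c1c(O)cc(OCc2ccccc2)cc1OCc1ccccc1 | intermediate
17 | (2R,3S)-7-(benzyloxy)-2-[4-(benzyloxy)-3-methoxyphenyl]-3-[(benzyloxy)methyl]-4-(dimethoxymethyl)-2,3-dihydro-1-benzofuran | COc1cc([C@@H]2Oc3c(OCc4ccccc4)ccc(C(OC)OC)c3[C@H]2COCc2ccccc2)ccc1OCc1ccccc1 | intermediate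
18 | (2S)-6,8-bis(benzyloxy)-2-[(2R,3S)-7-(benzyloxy)-2-[4-(benzyloxy)-3-methoxyphenyl]-3-[(benzyloxy)methyl]-2,3-dihydro-1-benzofuran-4-yl]-4H-1,3-benzodioxepin-5-one (acetal epimer of 19; interconverts with 19 under the acid of step 12) | COc1cc([C@@H]2Oc3c(OCc4ccccc4)ccc([C@H]4OCC(=O)c5c(OCc6ccccc6)cc(OCc6ccccc6)cc5O4)c3[C@H]2COCc2ccccc2)ccc1OCc1ccccc1 | intermediate
19 | (2R)-6,8-bis(benzyloxy)-2-[(2R,3S)-7-(benzyloxy)-2-[4-(benzyloxy)-3-methoxyphenyl]-3-[(benzyloxy)methyl]-2,3-dihydro-1-benzofuran-4-yl]-4H-1,3-benzodioxepin-5-one | COc1cc([C@@H]2Oc3c(OCc4ccccc4)ccc([C@@H]4OCC(=O)c5c(OCc6ccccc6)cc(OCc6ccccc6)cc5O4)c3[C@H]2COCc2ccccc2)ccc1OCc1ccccc1 | intermediate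
20 | lithium (2R)-6,8-bis(benzyloxy)-2-[(2R,3S)-7-(benzyloxy)-2-[4-(benzyloxy)-3-methoxyphenyl]-3-[(benzyloxy)methyl]-2,3-dihydro-1-benzofuran-4-yl]-2H-1,3-benzodioxepin-5-olate | COc1cc([C@@H]2Oc3c(OCc4ccccc4)ccc([C@@H]4OC=C(O[Li])c5c(OCc6ccccc6)cc(OCc6ccccc6)cc5O4)c3[C@H]2COCc2ccccc2)ccc1OCc1ccccc1 | intermediate
21 | (2R,3R)-5,7-bis(benzyloxy)-2-[(2R,3S)-7-(benzyloxy)-2-[4-(benzyloxy)-3-methoxyphenyl]-3-[(benzyloxy)methyl]-2,3-dihydro-1-benzofuran-4-yl]-3-hydroxy-2,3-dihydro-4H-chromen-4-one | COc1cc([C@@H]2Oc3c(OCc4ccccc4)ccc([C@H]4Oc5cc(OCc6ccccc6)cc(OCc6ccccc6)c5C(=O)[C@@H]4O)c3[C@H]2COCc2ccccc2)ccc1OCc1ccccc1 | intermediate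
22 | (2R,3R)-3,5,7-trihydroxy-2-[(2R,3S)-7-hydroxy-2-(4-hydroxy-3-methoxyphenyl)-3-(hydroxymethyl)-2,3-dihydro-1-benzofuran-4-yl]-2,3-dihydro-4H-chromen-4-one | COc1cc([C@@H]2Oc3c(O)ccc([C@H]4Oc5cc(O)cc(O)c5C(=O)[C@@H]4O)c3[C@H]2CO)ccc1O | target

**Step count and risks**
Total steps: 14. Longest linear sequence: 13 steps (steps 1–10, 12, 13, 14, from compound 1); step 11 is a one-step side branch.

Steps most likely to fail:

Step 13 (proposed new method). What may go wrong: loss of stereochemical memory at the migrating acetal carbon (rotation within the radical pair, or an ionising reopening of an epoxy ketone); bond formation at the ketone carbon of the semidione to the five-membered isomer; 5-exo reopening of an epoxy ketone with dehydration to an aurone; or no shift at all below the temperature at which the enolate decomposes. The fallback uses known chemistry, sets out from aldehyde 13 and acetophenone 14 and comes back at 21. Compound 14 is protected with MOMCl and i-Pr2NEt as 1-[2,4-bis(benzyloxy)-6-(methoxymethoxy)phenyl]ethan-1-one F1. Claisen–Schmidt condensation of F1 with 13 (KOH, EtOH/THF) should give (2E)-1-[2,4-bis(benzyloxy)-6-(methoxymethoxy)phenyl]-3-[(2R,3S)-7-(benzyloxy)-2-[4-(benzyloxy)-3-methoxyphenyl]-3-[(benzyloxy)methyl]-2,3-dihydro-1-benzofuran-4-yl]prop-2-en-1-one F2. Juliá–Colonna epoxidation (poly-L-leucine, urea–H2O2, DBU, THF; poly-D-leucine should the sense be opposite) should give, under catalyst control, [2,4-bis(benzyloxy)-6-(methoxymethoxy)phenyl]{(2R,3S)-3-[(2R,3S)-7-(benzyloxy)-2-[4-(benzyloxy)-3-methoxyphenyl]-3-[(benzyloxy)methyl]-2,3-dihydro-1-benzofuran-4-yl]oxiran-2-yl}methanone F3. HCl in MeOH/THF then removes the MOM group, and the freed phenol should open the epoxide 6-endo at the benzylic carbon with inversion to give 21.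

Step 12. What may go wrong: slow closure of the seven-membered mixed aryl/alkyl acetal by the weakly nucleophilic, hydrogen-bonded phenol, so that open-chain or oligomeric acetals accumulate; an equilibrium at the acetal carbon that lies on the side of the unwanted epimer would in addition cost extra passes through the equilibration. The fallback sets out from 13 and 16 and comes back at 19; it forms the acetal by oxidation instead of condensation. NaBH4 reduction of 13 gives [(2R,3S)-7-(benzyloxy)-2-[4-(benzyloxy)-3-methoxyphenyl]-3-[(benzyloxy)methyl]-2,3-dihydro-1-benzofuran-4-yl]methanol F4. Cl3CCN and DBU convert it into [(2R,3S)-7-(benzyloxy)-2-[4-(benzyloxy)-3-methoxyphenyl]-3-[(benzyloxy)methyl]-2,3-dihydro-1-benzofuran-4-yl]methyl 2,2,2-trichloroethanimidate F5. Acid-catalysed benzylation of the primary hydroxyl of 16 with F5 (TfOH, 5 mol %, CH2Cl2) should give 1-[2,4-bis(benzyloxy)-6-hydroxyphenyl]-2-{[(2R,3S)-7-(benzyloxy)-2-[4-(benzyloxy)-3-methoxyphenyl]-3-[(benzyloxy)methyl]-2,3-dihydro-1-benzofuran-4-yl]methoxy}ethan-1-one F6. DDQ (CH2Cl2, 4 Å molecular sieves) should then oxidise this para-alkoxybenzylic ether to the oxocarbenium ion, which the neighbouring phenol traps to give 19 together with its epimer 18; camphorsulfonic acid in toluene at 50 °C then interconverts the two as in step 12.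

Step 6. What may go wrong: erosion of enantio- or cis-selectivity because the carbenoid carbon is flanked by two ortho substituents, or diversion of the carbenoid into aromatic cycloaddition (Buchner reaction) on the electron-rich benzyl group or into dimerisation.

Further compounds
F1 | step 13 | 1-[2,4-bis(benzyloxy)-6-(methoxymethoxy)phenyl]ethan-1-one | CC(=O)c1c(OCOC)cc(OCc2ccccc2)cc1OCc1ccccc1
F2 | step 13 | (2E)-1-[2,4-bis(benzyloxy)-6-(methoxymethoxy)phenyl]-3-[(2R,3S)-7-(benzyloxy)-2-[4-(benzyloxy)-3-methoxyphenyl]-3-[(benzyloxy)methyl]-2,3-dihydro-1-benzofuran-4-yl]prop-2-en-1-one | COc1cc([C@@H]2Oc3c(OCc4ccccc4)ccc(/C=C/C(=O)c4c(OCOC)cc(OCc5ccccc5)cc4OCc4ccccc4)c3[C@H]2COCc2ccccc2)ccc1OCc1ccccc1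
F3 | step 13 | [2,4-bis(benzyloxy)-6-(methoxymethoxy)phenyl]{(2R,3S)-3-[(2R,3S)-7-(benzyloxy)-2-[4-(benzyloxy)-3-methoxyphenyl]-3-[(benzyloxy)methyl]-2,3-dihydro-1-benzofuran-4-yl]oxiran-2-yl}methanone | COc1cc([C@@H]2Oc3c(OCc4ccccc4)ccc([C@@H]4O[C@H]4C(=O)c4c(OCOC)cc(OCc5ccccc5)cc4OCc4ccccc4)c3[C@H]2COCc2ccccc2)ccc1OCc1ccccc1
F4 | step 12 | [(2R,3S)-7-(benzyloxy)-2-[4-(benzyloxy)-3-methoxyphenyl]-3-[(benzyloxy)methyl]-2,3-dihydro-1-benzofuran-4-yl]methanol | COc1cc([C@@H]2Oc3c(OCc4ccccc4)ccc(CO)c3[C@H]2COCc2ccccc2)ccc1OCc1ccccc1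
F5 | step 12 | [(2R,3S)-7-(benzyloxy)-2-[4-(benzyloxy)-3-methoxyphenyl]-3-[(benzyloxy)methyl]-2,3-dihydro-1-benzofuran-4-yl]methyl 2,2,2-trichloroethanimidate | COc1cc([C@@H]2Oc3c(OCc4ccccc4)ccc(COC(=N)C(Cl)(Cl)Cl)c3[C@H]2COCc2ccccc2)ccc1OCc1ccccc1
F6 | step 12 | 1-[2,4-bis(benzyloxy)-6-hydroxyphenyl]-2-{[(2R,3S)-7-(benzyloxy)-2-[4-(benzyloxy)-3-methoxyphenyl]-3-[(benzyloxy)methyl]-2,3-dihydro-1-benzofuran-4-yl]methoxy}ethan-1-one | COc1cc([C@@H]2Oc3c(OCc4ccccc4)ccc(COCC(=O)c4c(O)cc(OCc5ccccc5)cc4OCc4ccccc4)c3[C@H]2COCc2ccccc2)ccc1OCc1ccccc1
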